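**Retrosynthetic overview**
1. The acid comes from its methyl ester; the Z exocyclic alkene comes from a reductive 1,3-transposition (allylic diazene) of an allylic alcohol whose ring double bond is fixed at C2=C3.
2. That alcohol is cut at the carbinol–ring bond: a light-driven nickel/photoredox coupling of a dioxane aldehyde with a cyclohexa-1,4-dienyl triflate forms the key C–C bond.
3. Dioxane aldehyde: the C6 chain by allylation of a cyclic peroxyketal (C3 controls C6); the peroxide ring by ozonolysis then SN2 closure with inversion at C3; C2 and C3 from (S)-3-hydroxy-γ-butyrolactone by trans-methylation.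
4. Triflate: Birch reduction of a 6-silyloxy-1,1-dimethyltetralin made from 6-hydroxy-1-tetralone.
5. Ring order: both carbocycles are bought as the tetralone (the aromatic ring is only reduced); the 1,2-dioxane is the one ring built (step 5), before the fragments are joined.

Assumption: (S)-3-hydroxy-γ-butyrolactone and 6-hydroxy-1-tetralone are the purchased starting materials, all other reagents are catalogue chemicals, and numbers follow the forward route.

**Fragment 1: dioxane aldehyde**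

Step 1
Reactants: 1 (4S)-4-hydroxyoxolan-2-one
Product: 2 (3S,4S)-4-hydroxy-3-methyloxolan-2-one
Conditions: LiN(i-Pr)2 (2.2 equiv), THF/DMPU, −78 °C; MeI, −78 → −40 °C; aq. NH4Cl
Reagents that add atoms: iodomethane, CI
Why: Fráter–Seebach-type alkylation of the lactone alkoxide–enolate dianion; iodomethane enters the enolate face trans to the C4 alkoxide, so the purchased C4 centre sets C3 as (3S).

Step 2
Reactants: 2 (3S,4S)-4-hydroxy-3-methyloxolan-2-one
Product: 4 methyl (2S)-2-[(2S)-oxiran-2-yl]propanoate, via iodohydrin ester 3 (not isolated)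
Conditions: Me3SiI, MeOH, CH2Cl2, 0 → 20 °C; evaporate; Ag2O, MeCN, 40 °C
Reagents that add atoms: methanol, CO
Why: Silyl-assisted SN2 opening of the lactone at the primary carbon by iodide with methyl ester formation, then Ag2O-promoted Williamson closure of the iodohydrin; no stereocentre is touched and the neutral silver oxide avoids base-induced opening of the β,γ-epoxy ester.

Step 3
Reactants: 4 methyl (2S)-2-[(2S)-oxiran-2-yl]propanoate
Product: 5 methyl (2S,3R)-3-hydroxy-2,6-dimethylhept-6-enoate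
Conditions: (2-methylallyl)MgCl (1.5 equiv), CuI (10 mol %), THF, −78 → −40 °C; aq. NH4Cl
Reagents that add atoms: (2-methylallyl)magnesium chloride, CC(=C)C[Mg]Cl
Why: Copper-catalysed Grignard opening (SN2) of the terminal epoxide at the CH2 carbon, which at −78 °C should outrun addition to the ester; the carbinol centre is untouched (its descriptor becomes 3R only through changed CIP priorities).

Step 4
Reactants: 5 methyl (2S,3R)-3-hydroxy-2,6-dimethylhept-6-enoate
Product: 6 methyl (2S,3R)-3-(methanesulfonyloxy)-2,6-dimethylhept-6-enoate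
Conditions: MsCl, Et3N, CH2Cl2, −20 °C
Reagents that add atoms: methanesulfonyl chloride, CS(=O)(=O)Cl
Why: O-Sulfonylation with retention; low temperature and short contact with the amine keep the β-mesyloxy ester from eliminating.

Step 5
Reactants: 6 methyl (2S,3R)-3-(methanesulfonyloxy)-2,6-dimethylhept-6-enoate
Product: 8 methyl (2S)-2-[(3S)-6-methoxy-6-methyl-1,2-dioxan-3-yl]propanoate (both C6 epimers), via hydroperoxy ketal 7 (not isolated)
Conditions: O3, CH2Cl2/MeOH 4:1, −78 °C; N2 purge; evaporate at 0 °C; Cs2CO3, DMF, 0 → 20 °C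
Reagents that add atoms: ozone, [O-][O+]=O; methanol, CO
Why: Ozonolysis in methanol (Criegee carbonyl oxide trapped by MeOH) gives the hydroperoxy ketal, whose peroxide anion closes the ring by intramolecular Williamson-type SN2 (6-exo-tet) at C3 with inversion, turning the syn carbinol into the required (3S) peroxide centre; carbonate is too weak to enolise the ester.

Step 6
Reactants: 8 methyl (2S)-2-[(3S)-6-methoxy-6-methyl-1,2-dioxan-3-yl]propanoate
Product: 9 methyl (2S)-2-[(3S,6R)-6-methyl-6-(prop-2-en-1-yl)-1,2-dioxan-3-yl]propanoate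
Conditions: allylSiMe3 (3 equiv), Me3SiOTf (0.3 equiv), CH2Cl2, −78 °C
Reagents that add atoms: allyltrimethylsilane, C=CC[Si](C)(C)C
Why: Hosomi–Sakurai allylation of the cyclic peroxycarbenium ion (peroxyketal substitution); axial attack on the half-chair cation whose C3 side chain is pseudo-equatorial puts the allyl group cis to that side chain and leaves methyl equatorial, so C3 sets C6 and both ketal epimers converge.

Step 7
Reactants: 9 methyl (2S)-2-[(3S,6R)-6-methyl-6-(prop-2-en-1-yl)-1,2-dioxan-3-yl]propanoate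
Product: 11 methyl (2S)-2-[(3S,6S)-6-(3-hydroxypropyl)-6-methyl-1,2-dioxan-3-yl]propanoate, via alkylborane 10 (not isolated)
Conditions: 9-BBN, THF, 0 → 20 °C; then 30% H2O2, aq. NaOAc, 0 °C
Reagents that add atoms: hydrogen peroxide, OO
Why: Anti-Markovnikov hydroboration of the terminal alkene and buffered oxidation of the B–C bond; 9-BBN should leave the ester and the dialkyl peroxide alone.

Step 8
Reactants: 11 methyl (2S)-2-[(3S,6S)-6-(3-hydroxypropyl)-6-methyl-1,2-dioxan-3-yl]propanoate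
Product: 12 methyl (2S)-2-[(3S,6R)-6-methyl-6-(3-oxopropyl)-1,2-dioxan-3-yl]propanoate
Conditions: DMP, CH2Cl2, 20 °C
Reagents that add atoms: none
Why: Dess–Martin oxidation under non-basic conditions that do not disturb the peroxide or the ester α-centre.

**Fragment 2: bicyclic alkenyl triflate**

Step 9
Reactants: 13 6-hydroxy-3,4-dihydronaphthalen-1(2H)-one
Product: 14 6-[tert-butyl(dimethyl)silyl]oxy-3,4-dihydronaphthalen-1(2H)-one
Conditions: TBSCl, imidazole, DMF, 20 °C
Reagents that add atoms: tert-butyldimethylsilyl chloride, CC(C)(C)[Si](C)(C)Cl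
Why: Silyl ether formation; the aryl silyl ether survives dissolving-metal reduction and later releases a regiodefined enolate.

Step 10
Reactants: 14 6-[tert-butyl(dimethyl)silyl]oxy-3,4-dihydronaphthalen-1(2H)-one
Product: 15 tert-butyl[(5,5-dimethyl-5,6,7,8-tetrahydronaphthalen-2-yl)oxy]dimethylsilane
Conditions: TiCl4, Me2Zn (forms Me2TiCl2), CH2Cl2, −30 → 0 °C
Reagents that add atoms: dichlorodimethyltitanium, C[Ti](C)(Cl)Cl (made in the flask from dimethylzinc, C[Zn]C)
Why: Reetz geminal dimethylation of the aryl ketone (methyl addition, ionisation to the benzylic cation, second methyl transfer).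

Step 11
Reactants: 15 tert-butyl[(5,5-dimethyl-5,6,7,8-tetrahydronaphthalen-2-yl)oxy]dimethylsilane
Product: 16 tert-butyl[(5,5-dimethyl-1,4,5,6,7,8-hexahydronaphthalen-2-yl)oxy]dimethylsilane
Conditions: Li, NH3(l), THF, t-BuOH, −78 → −33 °C
Reagents that add atoms: none
Why: Birch reduction; the oxygen-bearing and the two alkyl-bearing ring carbons stay sp2, giving the 1,4-diene with the silyl enol ether double bond fixed at C2=C3 and the tetrasubstituted C4a=C8a alkene in place.

Step 12
Reactants: 16 tert-butyl[(5,5-dimethyl-1,4,5,6,7,8-hexahydronaphthalen-2-yl)oxy]dimethylsilane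
Product: 17 5,5-dimethyl-1,4,5,6,7,8-hexahydronaphthalen-2-yl trifluoromethanesulfonate
Conditions: CsF, PhNTf2, DME, 20 °C
Reagents that add atoms: N-phenylbis(trifluoromethanesulfonimide), O=S(=O)(N(c1ccccc1)S(=O)(=O)C(F)(F)F)C(F)(F)F
Why: Fluoride cleavage of the silyl enol ether and O-triflation of the enolate; without a proton source the enolate cannot equilibrate, so the C2=C3 regiochemistry from the Birch step is kept.

**Union and endgame**

Step 13
Reactants: 12 methyl (2S)-2-[(3S,6R)-6-methyl-6-(3-oxopropyl)-1,2-dioxan-3-yl]propanoate; 17 5,5-dimethyl-1,4,5,6,7,8-hexahydronaphthalen-2-yl trifluoromethanesulfonate (1.5 equiv)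
Product: 18 methyl (2S)-2-[(3S,6S)-6-[3-(5,5-dimethyl-1,4,5,6,7,8-hexahydronaphthalen-2-yl)-3-hydroxypropyl]-6-methyl-1,2-dioxan-3-yl]propanoate (both carbinol epimers)
Conditions: NiBr2·glyme (10 mol %), 4,4'-di-tert-butyl-2,2'-bipyridine (12 mol %), 2,4,5,6-tetrakis(carbazol-9-yl)isophthalonitrile (2 mol %), diethyl 2,6-dimethyl-1,4-dihydropyridine-3,5-dicarboxylate (1.5 equiv), 2,6-lutidine (2 equiv), DMA, 450 nm LEDs, 20 °C
Reagents that add atoms: none
Why: Proposed new method: a chromium-free, light-driven nickel-catalysed reductive 1,2-addition of an alkenyl triflate to an aldehyde, not yet shown for a cyclohexa-1,4-dienyl triflate or a peroxide-bearing aldehyde — the excited organic photocatalyst is quenched by the dihydropyridine, its radical anion reduces divalent nickel to zerovalent nickel, oxidative addition of 17 gives an alkenylnickel triflate that after one-electron reduction to monovalent alkenylnickel inserts the C=O of 12, and lutidinium protonates the nickel alkoxide; no stoichiometric metal reductant and no substrate-derived carbon radical is formed, so the dialkyl peroxide and the doubly allylic C–H bonds should survive; the closest known reaction types are the Nozaki–Hiyama–Kishi coupling, nickel-catalysed reductive addition of aryl halides to aldehydes with zinc, and nickel/photoredox allylation of aldehydes; the new carbinol centre forms as a mixture, which does not matter because step 14 destroys it.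

Step 14
Reactants: 18 methyl (2S)-2-[(3S,6S)-6-[3-(5,5-dimethyl-1,4,5,6,7,8-hexahydronaphthalen-2-yl)-3-hydroxypropyl]-6-methyl-1,2-dioxan-3-yl]propanoate
Product: 21 methyl (2S)-2-[(3S,6S)-6-[(3Z)-3-(5,5-dimethyl-3,4,5,6,7,8-hexahydronaphthalen-2(1H)-ylidene)propyl]-6-methyl-1,2-dioxan-3-yl]propanoate, via sulfonylhydrazine adduct 19 (not isolated), via allylic diazene 20 (not isolated)
Conditions: 2-nitrobenzenesulfonohydrazide (NBSH), PPh3, DEAD, N-methylmorpholine/THF, −30 °C; then 20 °C
Reagents that add atoms: none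
Why: Myers reductive 1,3-transposition (Mitsunobu displacement by NBSH, loss of sulfinic acid, retro-ene loss of N2 from the allylic diazene) delivers hydrogen to ring C3 and moves the double bond to the exocyclic position; the side chain sits pseudo-equatorial in the cyclic transition state, so it ends trans to C3 and cis to C1 (Z), and both carbinol epimers converge.

Step 15
Reactants: 21 methyl (2S)-2-[(3S,6S)-6-[(3Z)-3-(5,5-dimethyl-3,4,5,6,7,8-hexahydronaphthalen-2(1H)-ylidene)propyl]-6-methyl-1,2-dioxan-3-yl]propanoate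
Product: 22 (2S)-2-[(3S,6S)-6-[(3Z)-3-(5,5-dimethyl-3,4,5,6,7,8-hexahydronaphthalen-2(1H)-ylidene)propyl]-6-methyl-1,2-dioxan-3-yl]propanoic acid
Conditions: LiOH, THF/MeOH/H2O, 0 → 20 °C; then 1 M HCl to pH 4, 0 °C
Reagents that add atoms: lithium hydroxide, [Li+].[OH-]
Why: Saponification of the methyl ester under conditions used for related 1,2-dioxane propanoates; cold hydroxide should not trigger retro-oxa-Michael opening or C2 epimerisation.

**Compound list**
1 | (4S)-4-hydroxyoxolan-2-one [(S)-3-hydroxy-γ-butyrolactone] | O=C1C[C@H](O)CO1 | starting material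
2 | (3S,4S)-4-hydroxy-3-methyloxolan-2-one (trans) | O=C1[C@@H](C)[C@H](O)CO1 | intermediate
3 | methyl (2S,3S)-3-hydroxy-4-iodo-2-methylbutanoate | COC(=O)[C@@H](C)[C@H](O)CI | intermediate
4 | methyl (2S)-2-[(2S)-oxiran-2-yl]propanoate | COC(=O)[C@@H](C)[C@H]1CO1 | intermediate
5 | methyl (2S,3R)-3-hydroxy-2,6-dimethylhept-6-enoate | COC(=O)[C@@H](C)[C@H](O)CCC(C)=C | intermediate
6 | methyl (2S,3R)-3-(methanesulfonyloxy)-2,6-dimethylhept-6-enoate | COC(=O)[C@@H](C)[C@H](OS(C)(=O)=O)CCC(C)=C | intermediate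
7 | methyl (2S,3R)-6-hydroperoxy-6-methoxy-3-(methanesulfonyloxy)-2-methylheptanoate (C6 epimers) | COC(=O)[C@@H](C)[C@H](OS(C)(=O)=O)CCC(C)(OC)OO | intermediate
8 | methyl (2S)-2-[(3S)-6-methoxy-6-methyl-1,2-dioxan-3-yl]propanoate (C6 epimers) | COC(=O)[C@@H](C)[C@@H]1CCC(C)(OC)OO1 | intermediate
9 | methyl (2S)-2-[(3S,6R)-6-methyl-6-(prop-2-en-1-yl)-1,2-dioxan-3-yl]propanoate | COC(=O)[C@@H](C)[C@@H]1CC[C@](C)(CC=C)OO1 | intermediate
10 | methyl (2S)-2-[(3S,6S)-6-[3-(9-borabicyclo[3.3.1]nonan-9-yl)propyl]-6-methyl-1,2-dioxan-3-yl]propanoate | COC(=O)[C@@H](C)[C@@H]1CC[C@](C)(CCCB2C3CCCC2CCC3)OO1 | intermediate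
11 | methyl (2S)-2-[(3S,6S)-6-(3-hydroxypropyl)-6-methyl-1,2-dioxan-3-yl]propanoate | COC(=O)[C@@H](C)[C@@H]1CC[C@](C)(CCCO)OO1 | intermediate
12 | methyl (2S)-2-[(3S,6R)-6-methyl-6-(3-oxopropyl)-1,2-dioxan-3-yl]propanoate | COC(=O)[C@@H](C)[C@@H]1CC[C@](C)(CCC=O)OO1 | intermediate
13 | 6-hydroxy-3,4-dihydronaphthalen-1(2H)-one (6-hydroxy-1-tetralone) | O=C1CCCc2cc(O)ccc12 | starting material
14 | 6-[tert-butyl(dimethyl)silyl]oxy-3,4-dihydronaphthalen-1(2H)-one | O=C1CCCc2cc(O[Si](C)(C)C(C)(C)C)ccc12 | intermediate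
15 | tert-butyl[(5,5-dimethyl-5,6,7,8-tetrahydronaphthalen-2-yl)oxy]dimethylsilane | CC1(C)CCCc2cc(O[Si](C)(C)C(C)(C)C)ccc12 | intermediate
16 | tert-butyl[(5,5-dimethyl-1,4,5,6,7,8-hexahydronaphthalen-2-yl)oxy]dimethylsilane | CC1(C)CCCC2=C1CC=C(O[Si](C)(C)C(C)(C)C)C2 | intermediate
17 | 5,5-dimethyl-1,4,5,6,7,8-hexahydronaphthalen-2-yl trifluoromethanesulfonate | CC1(C)CCCC2=C1CC=C(OS(=O)(=O)C(F)(F)F)C2 | intermediate
18 | methyl (2S)-2-[(3S,6S)-6-[3-(5,5-dimethyl-1,4,5,6,7,8-hexahydronaphthalen-2-yl)-3-hydroxypropyl]-6-methyl-1,2-dioxan-3-yl]propanoate (carbinol epimers) | COC(=O)[C@@H](C)[C@@H]1CC[C@](C)(CCC(O)C2=CCC3=C(CCCC3(C)C)C2)OO1 | intermediate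
19 | methyl (2S)-2-[(3S,6S)-6-{3-(5,5-dimethyl-1,4,5,6,7,8-hexahydronaphthalen-2-yl)-3-[1-(2-nitrobenzenesulfonyl)hydrazin-1-yl]propyl}-6-methyl-1,2-dioxan-3-yl]propanoate | COC(=O)[C@@H](C)[C@@H]1CC[C@](C)(CCC(N(N)S(=O)(=O)c4ccccc4[N+](=O)[O-])C2=CCC3=C(CCCC3(C)C)C2)OO1 | intermediate
20 | methyl (2S)-2-[(3S,6S)-6-[3-diazenyl-3-(5,5-dimethyl-1,4,5,6,7,8-hexahydronaphthalen-2-yl)propyl]-6-methyl-1,2-dioxan-3-yl]propanoate | COC(=O)[C@@H](C)[C@@H]1CC[C@](C)(CCC(N=N)C2=CCC3=C(CCCC3(C)C)C2)OO1 | intermediate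
21 | methyl (2S)-2-[(3S,6S)-6-[(3Z)-3-(5,5-dimethyl-3,4,5,6,7,8-hexahydronaphthalen-2(1H)-ylidene)propyl]-6-methyl-1,2-dioxan-3-yl]propanoate | COC(=O)[C@@H](C)[C@@H]1CC[C@](C)(CC/C=C2/CCC3=C(CCCC3(C)C)C2)OO1 | intermediate
22 | (2S)-2-[(3S,6S)-6-[(3Z)-3-(5,5-dimethyl-3,4,5,6,7,8-hexahydronaphthalen-2(1H)-ylidene)propyl]-6-methyl-1,2-dioxan-3-yl]propanoic acid | C[C@H](C(=O)O)[C@@H]1CC[C@](C)(CC/C=C2/CCC3=C(CCCC3(C)C)C2)OO1 | target

**Step count and risks**
Total steps: 15. Longest linear sequence: 11 (steps 1–8, then 13–15).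

The three steps most likely to fail:

Step 5 (ozonolysis and peroxide ring closure). The mesylate sits β to the ester, so elimination to the enoate can compete with the 6-exo SN2 closure. The fallback sets out from 5 and comes back at 8, carrying C1 at the alcohol level so that no acidic hydrogen flanks the leaving group. LiAlH4 in THF reduces 5 to (2R,3R)-2,6-dimethylhept-6-ene-1,3-diol F1. TBDPSCl/imidazole protects the primary hydroxyl to give (2R,3R)-1-{[tert-butyl(diphenyl)silyl]oxy}-2,6-dimethylhept-6-en-3-ol F2, and MsCl/Et3N gives (2R,3R)-1-{[tert-butyl(diphenyl)silyl]oxy}-2,6-dimethylhept-6-en-3-yl methanesulfonate F3. Ozonolysis in MeOH followed by KOt-Bu/18-crown-6 in toluene closes the ring with inversion to tert-butyl{(2R)-2-[(3S)-6-methoxy-6-methyl-1,2-dioxan-3-yl]propoxy}diphenylsilane F4. TBAF frees (2R)-2-[(3S)-6-methoxy-6-methyl-1,2-dioxan-3-yl]propan-1-ol F5, TEMPO/PhI(OAc)2 in wet MeCN oxidises it to (2S)-2-[(3S)-6-methoxy-6-methyl-1,2-dioxan-3-yl]propanoic acid F6, and Me3SiCHN2 in MeOH/toluene returns 8.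

Step 13 (the proposed nickel/photoredox alkenylation). It may fail through protodetriflation or dimerisation of 17, aromatisation of the cyclohexa-1,4-diene, or attack of low-valent nickel on the peroxide. The fallback uses known chemistry, sets out from 17 and comes back at 18. Miyaura borylation (B2pin2, PdCl2(PPh3)2, PPh3, KOPh, toluene, 50 °C) gives 2-(5,5-dimethyl-1,4,5,6,7,8-hexahydronaphthalen-2-yl)-4,4,5,5-tetramethyl-1,3,2-dioxaborolane F7. Rhodium-catalysed 1,2-addition of this alkenylboronate to aldehyde 12 ([Rh(OH)(cod)]2, dioxane/H2O, 50 °C) gives 18.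

Step 14 (Myers transposition). The Mitsunobu displacement at a carbinol flanked by a fully substituted alkene carbon may be slow, may leak into the SN2' mode, or PPh3 may attack the peroxide. The Z preference is argued by analogy and is not demonstrated for this ring system. The fallback sets out from 18 and comes back at 21 without any Mitsunobu step. DMP oxidation gives the enone methyl (2S)-2-[(3S,6R)-6-[3-(5,5-dimethyl-1,4,5,6,7,8-hexahydronaphthalen-2-yl)-3-oxopropyl]-6-methyl-1,2-dioxan-3-yl]propanoate F8. TsNHNH2 in MeOH gives the tosylhydrazone methyl (2S)-2-[(3S,6S)-6-{3-(5,5-dimethyl-1,4,5,6,7,8-hexahydronaphthalen-2-yl)-3-[(4-methylbenzenesulfonyl)hydrazinylidene]propyl}-6-methyl-1,2-dioxan-3-yl]propanoate F9. Kabalka reduction (catecholborane, CHCl3, 0 °C; then NaOAc·3H2O, 60 °C) passes through the same allylic diazene 20 to 21. This fallback does not address the geometric selectivity, only the Mitsunobu step.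

**Further compounds**
F1 | step 5 | (2R,3R)-2,6-dimethylhept-6-ene-1,3-diol | OC[C@@H](C)[C@H](O)CCC(C)=C
F2 | step 5 | (2R,3R)-1-{[tert-butyl(diphenyl)silyl]oxy}-2,6-dimethylhept-6-en-3-ol | CC(C)(C)[Si](c1ccccc1)(c1ccccc1)OC[C@@H](C)[C@H](O)CCC(C)=C
F3 | step 5 | (2R,3R)-1-{[tert-butyl(diphenyl)silyl]oxy}-2,6-dimethylhept-6-en-3-yl methanesulfonate | CC(C)(C)[Si](c1ccccc1)(c1ccccc1)OC[C@@H](C)[C@H](OS(C)(=O)=O)CCC(C)=C
F4 | step 5 | tert-butyl{(2R)-2-[(3S)-6-methoxy-6-methyl-1,2-dioxan-3-yl]propoxy}diphenylsilane | CC(C)(C)[Si](c1ccccc1)(c1ccccc1)OC[C@@H](C)[C@@H]1CCC(C)(OC)OO1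
F5 | step 5 | (2R)-2-[(3S)-6-methoxy-6-methyl-1,2-dioxan-3-yl]propan-1-ol | OC[C@@H](C)[C@@H]1CCC(C)(OC)OO1
F6 | step 5 | (2S)-2-[(3S)-6-methoxy-6-methyl-1,2-dioxan-3-yl]propanoic acid | OC(=O)[C@@H](C)[C@@H]1CCC(C)(OC)OO1
F7 | step 13 | 2-(5,5-dimethyl-1,4,5,6,7,8-hexahydronaphthalen-2-yl)-4,4,5,5-tetramethyl-1,3,2-dioxaborolane | CC1(C)CCCC2=C1CC=C(B3OC(C)(C)C(C)(C)O3)C2
F8 | step 14 | methyl (2S)-2-[(3S,6R)-6-[3-(5,5-dimethyl-1,4,5,6,7,8-hexahydronaphthalen-2-yl)-3-oxopropyl]-6-methyl-1,2-dioxan-3-yl]propanoate | COC(=O)[C@@H](C)[C@@H]1CC[C@](C)(CCC(=O)C2=CCC3=C(CCCC3(C)C)C2)OO1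
F9 | step 14 | methyl (2S)-2-[(3S,6S)-6-{3-(5,5-dimethyl-1,4,5,6,7,8-hexahydronaphthalen-2-yl)-3-[(4-methylbenzenesulfonyl)hydrazinylidene]propyl}-6-methyl-1,2-dioxan-3-yl]propanoate | COC(=O)[C@@H](C)[C@@H]1CC[C@](C)(CCC(=NNS(=O)(=O)c4ccc(C)cc4)C2=CCC3=C(CCCC3(C)C)C2)OO1
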